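**Retrosynthetic overview**

- Feature: the target has only two stereocentres, C2 of each 2-methylbutanoyl chain, each bonded to the C1 ketone carbonyl on ring A or ring B. Both are epimerisable, far apart and constitutionally equivalent, so they are made together and late.
- Disconnection 1 (key): both C1–C2 bonds of the acyl chains, back to a bis-aldehyde and two (E)-crotyl boronates. The vinyl ends later become the ethyl ends and the carbinols the ketones.
- Disconnection 2: the two aryl–CH bonds at the bridging carbon, back to two prenylated formylphloroglucinols and 6-methylheptanal. Disconnection 3: the aryl–prenyl bond.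
- No ring is formed. Rings A and B are both bought as 2,4,6-trihydroxybenzaldehyde, whose formyl group first blocks one ring carbon and later anchors the acyl chain.

Key step: step 4

Assumption: the (R)-phosphoric acid is taken to direct the crotyl group to the Re face of the formyl group, as with unhindered aryl aldehydes; if the 2,6-bis(alkoxy)aryl aldehyde responds in the opposite sense, the (S)-acid is used with no other change.

**Route**

Step 1
Reactants: 1 2,4,6-trihydroxybenzaldehyde; 2 prenyl bromide (1-bromo-3-methylbut-2-ene)
Product: 3 2,4,6-trihydroxy-3-(3-methylbut-2-en-1-yl)benzaldehyde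
Conditions: 2 (0.9 equiv), DBU (1.0 equiv), THF, 0 → 23 °C
Reagents that add atoms: none
Why: Base-mediated C-alkylation of the ambident phloroglucinol phenoxide (C-prenylation of an acylphloroglucinol-type ring) should occur at a free ring carbon, the two free positions of 1 being equivalent, and the deficit of bromide holds back a second alkylation.

Step 2
Reactants: 3 2,4,6-trihydroxy-3-(3-methylbut-2-en-1-yl)benzaldehyde (2.1 equiv); 4 6-methylheptanal (1.0 equiv)
Product: 6 5,5'-(6-methylheptane-1,1-diyl)bis[2,4,6-trihydroxy-3-(3-methylbut-2-en-1-yl)benzaldehyde], via ortho-quinone methide 5 (not isolated)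
Conditions: piperidine (20 mol%), AcOH (20 mol%), MeOH, 23 → 45 °C
Reagents that add atoms: none
Why: Amine-salt-catalysed Knoevenagel-type condensation of 4 at C5, the only free ring carbon of 3, should give ortho-quinone methide 5, which a second molecule of 3 captures by Michael (Friedel–Crafts-type) addition in the classical 2:1 phenol–aldehyde condensation, while the ring formyl group, a hydrogen-bonded vinylogous acid carbonyl, is far less electrophilic than the aliphatic aldehyde and stays out of the reaction.

Step 3
Reactants: 6 5,5'-(6-methylheptane-1,1-diyl)bis[2,4,6-trihydroxy-3-(3-methylbut-2-en-1-yl)benzaldehyde]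
Product: 7 5,5'-(6-methylheptane-1,1-diyl)bis[2,4,6-tris(methoxymethoxy)-3-(3-methylbut-2-en-1-yl)benzaldehyde]
Conditions: NaH (8 equiv), MOMCl (9 equiv), DMF, 0 → 23 °C, under argon
Reagents that add atoms: chloromethyl methyl ether (MOMCl), COCCl
Why: Williamson-type O-alkylation of all six phenoxides with the hard electrophile MOMCl should be complete because NaH also frees the hydroxyls that are hydrogen-bonded to the formyl groups, and the fully substituted rings leave no carbon open to alkylation without loss of aromaticity.

Step 4
Reactants: 7 5,5'-(6-methylheptane-1,1-diyl)bis[2,4,6-tris(methoxymethoxy)-3-(3-methylbut-2-en-1-yl)benzaldehyde]; 8 (E)-crotylboronic acid pinacol ester (3 equiv)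
Product: 10 hexakis(methoxymethyl) bis-homoallylic alcohol in which each formyl carbon of 7 has become a (1R,2R)-1-hydroxy-2-methylbut-3-en-1-yl group, via bis(pinacol borate) adduct 9 (not isolated)
Conditions: (R)-3,3'-bis(2,4,6-triisopropylphenyl)-1,1'-binaphthyl-2,2'-diyl hydrogen phosphate (10 mol%), 4 Å molecular sieves, toluene, −30 → 0 °C; then aq. NaHCO3; chromatography on Et3N-deactivated silica
Reagents that add atoms: none
Why: The phosphoric acid binds the boronate by a hydrogen bond from its P–OH to a pinacol oxygen while its P=O oxygen engages the formyl C–H, and the crotyl group passes to the aldehyde carbon through a closed six-membered chair transition state with boron on the carbonyl oxygen, giving first the O-boryl adduct 9, which is hydrolysed on work-up. The closest known reaction type is the chiral-phosphoric-acid-catalysed allyl- and crotylboration of aryl aldehydes with pinacol boronates, run here twice on one molecule; two C–C bonds form and no ring closes. Each carbinol carbon (1R) is set by the catalyst, which exposes the Re face of the formyl group, and each methyl-bearing carbon (2R) follows from the (E)-geometry of 8, because the chair places the crotyl methyl equatorial and gives the anti adduct. The step needs high facial selectivity at two formyl groups that are each flanked by two methoxymethoxy groups, together with a slow uncatalysed background; the low intrinsic reactivity of pinacol boronates provides the second, and the position of the formyl groups on separate, distant rings makes each addition an independent catalyst-controlled event. The two formyl groups of the mirror-symmetric 7 are enantiotopic, but the same bis-adduct results whichever reacts first, and a wrongly set arm leads to a diastereomer of 10 rather than to its enantiomer, which should raise the enantiomeric purity of 10. Only aldehydes react, so the prenyl alkenes and the acetals should be untouched.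

Step 5
Reactants: 10 hexakis(methoxymethyl) bis[(1R,2R)-1-hydroxy-2-methylbut-3-en-1-yl] compound
Product: 11 hexakis(methoxymethyl) bis[(1R,2R)-1-hydroxy-2-methylbutyl] compound
Conditions: 2-nitrobenzenesulfonylhydrazide (excess, in portions), Et3N, CH2Cl2, 23 °C
Reagents that add atoms: none
Why: Diimide, released from the sulfonylhydrazide, transfers two hydrogens in a concerted syn fashion and reduces monosubstituted alkenes far faster than the trisubstituted prenyl alkenes, so the two vinyl groups should become ethyl groups without change at any stereocentre.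

Step 6
Reactants: 11 hexakis(methoxymethyl) bis[(1R,2R)-1-hydroxy-2-methylbutyl] compound
Product: 12 5,5'-(6-methylheptane-1,1-diyl)bis{(2R)-2-methyl-1-[2,4,6-tris(methoxymethoxy)-3-(3-methylbut-2-en-1-yl)phenyl]butan-1-one}
Conditions: Dess–Martin periodinane (3 equiv), pyridine, CH2Cl2, 0 → 23 °C
Reagents that add atoms: none
Why: Dess–Martin oxidation of the two secondary benzylic alcohols under buffered, near-neutral conditions should give the aryl ketones, and because each ketone is twisted out of the ring plane by its two ortho substituents it enolises slowly, so the adjacent (R)-methyl centres should survive.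

Step 7
Reactants: 12 5,5'-(6-methylheptane-1,1-diyl)bis{(2R)-2-methyl-1-[2,4,6-tris(methoxymethoxy)-3-(3-methylbut-2-en-1-yl)phenyl]butan-1-one}
Product: 13 5,5'-(6-methylheptane-1,1-diyl)bis{(2R)-2-methyl-1-[2,4,6-trihydroxy-3-(3-methylbut-2-en-1-yl)phenyl]butan-1-one} (CNP0245910.1)
Conditions: HCl (about 1 M) in MeOH, 23 °C
Reagents that add atoms: none
Why: Acid-catalysed acetal methanolysis should remove the six methoxymethyl ethers as dimethoxymethane, and dilute acid at ambient temperature is chosen so that the prenyl groups do not add to the neighbouring hydroxyls and the ketone α-centres do not epimerise.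

**Compound list**

1 | 2,4,6-trihydroxybenzaldehyde | O=Cc1c(O)cc(O)cc1O | starting material
2 | prenyl bromide (1-bromo-3-methylbut-2-ene) | CC(C)=CCBr | starting material
3 | 2,4,6-trihydroxy-3-(3-methylbut-2-en-1-yl)benzaldehyde | O=Cc1c(O)cc(O)c(CC=C(C)C)c1O | intermediate
4 | 6-methylheptanal | CC(C)CCCCC=O | starting material
5 | ortho-quinone methide: 2,4-dihydroxy-5-(6-methylheptylidene)-3-(3-methylbut-2-en-1-yl)-6-oxocyclohexa-1,3-diene-1-carbaldehyde (not isolated) | O=CC1=C(O)C(CC=C(C)C)=C(O)C(=CCCCCC(C)C)C1=O | intermediate
6 | 5,5'-(6-methylheptane-1,1-diyl)bis[2,4,6-trihydroxy-3-(3-methylbut-2-en-1-yl)benzaldehyde] | O=Cc1c(O)c(CC=C(C)C)c(O)c(C(CCCCC(C)C)c2c(O)c(CC=C(C)C)c(O)c(C=O)c2O)c1O | intermediate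
7 | 5,5'-(6-methylheptane-1,1-diyl)bis[2,4,6-tris(methoxymethoxy)-3-(3-methylbut-2-en-1-yl)benzaldehyde] | O=Cc1c(OCOC)c(CC=C(C)C)c(OCOC)c(C(CCCCC(C)C)c2c(OCOC)c(CC=C(C)C)c(OCOC)c(C=O)c2OCOC)c1OCOC | intermediate
8 | (E)-crotylboronic acid pinacol ester | C/C=C/CB1OC(C)(C)C(C)(C)O1 | starting material
9 | bis(pinacol borate) adduct: compound 10 with a 4,4,5,5-tetramethyl-1,3,2-dioxaborolan-2-yl group on each carbinol oxygen (not isolated) | C=C[C@@H](C)[C@@H](OB3OC(C)(C)C(C)(C)O3)c1c(OCOC)c(CC=C(C)C)c(OCOC)c(C(CCCCC(C)C)c2c(OCOC)c(CC=C(C)C)c(OCOC)c([C@H](OB3OC(C)(C)C(C)(C)O3)[C@H](C)C=C)c2OCOC)c1OCOC | intermediate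
10 | hexakis(methoxymethyl) bis[(1R,2R)-1-hydroxy-2-methylbut-3-en-1-yl] compound (anti, both arms) | C=C[C@@H](C)[C@@H](O)c1c(OCOC)c(CC=C(C)C)c(OCOC)c(C(CCCCC(C)C)c2c(OCOC)c(CC=C(C)C)c(OCOC)c([C@H](O)[C@H](C)C=C)c2OCOC)c1OCOC | intermediate
11 | hexakis(methoxymethyl) bis[(1R,2R)-1-hydroxy-2-methylbutyl] compound | CC[C@@H](C)[C@@H](O)c1c(OCOC)c(CC=C(C)C)c(OCOC)c(C(CCCCC(C)C)c2c(OCOC)c(CC=C(C)C)c(OCOC)c([C@H](O)[C@H](C)CC)c2OCOC)c1OCOC | intermediate
12 | 5,5'-(6-methylheptane-1,1-diyl)bis{(2R)-2-methyl-1-[2,4,6-tris(methoxymethoxy)-3-(3-methylbut-2-en-1-yl)phenyl]butan-1-one} | CC[C@@H](C)C(=O)c1c(OCOC)c(CC=C(C)C)c(OCOC)c(C(CCCCC(C)C)c2c(OCOC)c(CC=C(C)C)c(OCOC)c(C(=O)[C@H](C)CC)c2OCOC)c1OCOC | intermediate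
13 | 5,5'-(6-methylheptane-1,1-diyl)bis{(2R)-2-methyl-1-[2,4,6-trihydroxy-3-(3-methylbut-2-en-1-yl)phenyl]butan-1-one} (CNP0245910.1) | CC[C@@H](C)C(=O)c1c(O)c(CC=C(C)C)c(O)c(C(CCCCC(C)C)c2c(O)c(CC=C(C)C)c(O)c(C(=O)[C@H](C)CC)c2O)c1O | target

**Step count**

Total steps: 7. Longest linear sequence: 7 steps (1 → 13); 2, 4 and 8 are bought.

**Steps most likely to fail**

1. Step 4 (key step). The addition may be slow at formyl groups that each carry two ortho methoxymethoxy groups. Facial selectivity may be poor at such a hindered aldehyde, and an uncatalysed background addition on warming, or Z-isomer in 8, would erode the C2 configuration. Each wrongly set arm gives a diastereomer of 10 that is hard to remove once the carbinols are oxidised.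

   Fallback (stoichiometric reagent control by Brown crotylboration, from 7 back to 10): trans-but-2-ene is metalated with n-BuLi/KOt-Bu (THF, −45 °C) to (E)-crotylpotassium F1. Addition of (+)-B-methoxydiisopinocampheylborane, the borane derived from (−)-α-pinene and the antipode expected by the usual model for aryl aldehydes to give the (1R,2R) adduct, gives potassium (E)-crotyl(methoxy)diisopinocampheylborate F2. BF3·OEt2 at −78 °C removes methoxide to leave (E)-crotyldiisopinocampheylborane F3. F3 adds to both formyl groups of 7 at −78 °C through the same chair transition state, giving the bis(diisopinocampheylborinate) adduct F4, and NaOH/H2O2 work-up releases 10, which rejoins the route at step 5.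

2. Step 2. The second arylation may stall, the enolisable aldehyde 4 may self-condense under amine catalysis, and ortho-quinone methide 5 may tautomerise to an alkenylphenol or oligomerise before it is captured.

   Fallback (stepwise assembly through an isolated ortho-quinone methide precursor, from 3 and 4 back to 6): 3, 4 and morpholine (1 equiv each, EtOH, 23 °C) combine in a Betti-type three-component Mannich reaction to the Mannich base 2,4,6-trihydroxy-3-(3-methylbut-2-en-1-yl)-5-[6-methyl-1-(morpholin-4-yl)heptyl]benzaldehyde F5, which is purified. F5 is then heated with a second equivalent of 3 (toluene, 80 °C), where loss of morpholine regenerates 5 in low concentration in the presence of its trap and should give 6, which rejoins the route at step 3.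

3. Step 7. Under acid a prenyl group may cyclise onto a neighbouring hydroxyl, the bridging aryl–CH bonds may cleave, the ketone α-centres may epimerise, or removal of the six acetals may stop short.

   Fallback (protecting-group-free chiral-pool route, from 2 and 4 directly to 13): phloroglucinol is acylated with (R)-2-methylbutanoic acid (BF3·OEt2, 60 °C, Friedel–Crafts acylation) to (R)-2-methyl-1-(2,4,6-trihydroxyphenyl)butan-1-one F6. C-prenylation with 2 (DBU, THF, as in step 1) gives (R)-2-methyl-1-[2,4,6-trihydroxy-3-(3-methylbut-2-en-1-yl)phenyl]butan-1-one F7. The 2:1 condensation with 4 (piperidine/AcOH, MeOH, as in step 2) then proceeds through the acyl ortho-quinone methide F8 to 13. This path exposes the α-centre to the Lewis-acidic acylation, where partial racemisation is possible, which is why it is held in reserve.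

**Further compounds**

F1 | step 4 | (E)-crotylpotassium | C/C=C/C[K]
F2 | step 4 | potassium (E)-crotyl(methoxy)diisopinocampheylborate | [K+].C/C=C/C[B-](OC)([C@H]1C[C@H]2C[C@@H]([C@@H]1C)C2(C)C)[C@H]1C[C@H]2C[C@@H]([C@@H]1C)C2(C)C
F3 | step 4 | (E)-crotyldiisopinocampheylborane from (−)-α-pinene | C/C=C/CB([C@H]1C[C@H]2C[C@@H]([C@@H]1C)C2(C)C)[C@H]1C[C@H]2C[C@@H]([C@@H]1C)C2(C)C
F4 | step 4 | bis(diisopinocampheylborinate) adduct of 10 | C=C[C@@H](C)[C@@H](OB([C@H]3C[C@H]4C[C@@H]([C@@H]3C)C4(C)C)[C@H]3C[C@H]4C[C@@H]([C@@H]3C)C4(C)C)c1c(OCOC)c(CC=C(C)C)c(OCOC)c(C(CCCCC(C)C)c2c(OCOC)c(CC=C(C)C)c(OCOC)c([C@H](OB([C@H]3C[C@H]4C[C@@H]([C@@H]3C)C4(C)C)[C@H]3C[C@H]4C[C@@H]([C@@H]3C)C4(C)C)[C@H](C)C=C)c2OCOC)c1OCOC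
F5 | step 2 | 2,4,6-trihydroxy-3-(3-methylbut-2-en-1-yl)-5-[6-methyl-1-(morpholin-4-yl)heptyl]benzaldehyde | O=Cc1c(O)c(CC=C(C)C)c(O)c(C(CCCCC(C)C)N2CCOCC2)c1O
F6 | step 7 | (R)-2-methyl-1-(2,4,6-trihydroxyphenyl)butan-1-one | CC[C@@H](C)C(=O)c1c(O)cc(O)cc1O
F7 | step 7 | (R)-2-methyl-1-[2,4,6-trihydroxy-3-(3-methylbut-2-en-1-yl)phenyl]butan-1-one | CC[C@@H](C)C(=O)c1c(O)cc(O)c(CC=C(C)C)c1O
F8 | step 7 | acyl ortho-quinone methide: (R)-3,5-dihydroxy-2-(2-methylbutanoyl)-6-(6-methylheptylidene)-4-(3-methylbut-2-en-1-yl)cyclohexa-2,4-dien-1-one | CC[C@@H](C)C(=O)C1=C(O)C(CC=C(C)C)=C(O)C(=CCCCCC(C)C)C1=O
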